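## The problem

Target 19 consists of two isobutyrylphloroglucinol units joined by one CH2 (C7). Ring A is dearomatised (C1 quaternary with methyl and prenyl, C2 and C6 enolised carbonyls, C3 bearing C7, C4 the ring ketone, C5 bearing isobutyryl); ring B is a fully substituted benzene (chromene numbers with primes, C8' bearing C7); ring C is its fused 2,2-dimethylpyran. The only stereocentre, C1, lies between two carbonyl-derived carbons of the same kind. It is stereogenic only because C3 carries the bridge and C5 the acyl group, so no second stereocentre can relay to it and it cannot be corrected by epimerisation. C3 and C8' are both nucleophilic carbons of trioxygenated rings, so a bridge made from a one-carbon dielectrophile faces homo- against hetero-coupling, and such bridges exchange partners by retro-Michael cleavage under base or heat. Ring B must carry the pyran oxygen O1' para to its isobutyryl group, which is one of two possible chromene orientations. The prenyl and chromene alkenes sit next to enol and phenol hydroxyls: they cyclise under strong acid and exclude hydrogenation, and the enol-trione is sensitive to oxidants. The feature that opens the problem is a pair of 1,6-relations: O7' of ring B reaches C4 of ring A along C7'–C8'–C7–C3, and the oxygen of the isobutyryl group on C5 reaches C2 along C(acyl)–C5–C6–C1. Trading the bonds C4–C5 and C2–C3 for two imaginary bonds O7'–C4 and O(acyl)–C2 therefore turns 19 into two six-membered lactones, dihydrocoumarin 11 and pyran-2,4-dione 17, whose formulae (C18H20O5 and C14H20O3) add up exactly to C32H40O8. In 17 the unit C2–C1–C6 is a methyl(prenyl)malonyl group whose two carbonyls already differ (lactone and ketone), so the stereochemical problem shrinks to one quaternary carbon in a small ring.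

## Retrosynthesis

(Ring A labels C1–C6 are kept for the same atoms in all precursors.)

**Cut C4–C5 (19 to 18).** C4 is returned to O7' as an aryl ester, which gives acyl lactone 18. Of the six ring A bonds, this is the one whose forward formation needs only a soft, doubly stabilised enolate (C5) and an activated ester held six atoms away. The neighbouring cut C5–C6 would require acylation next to the quaternary carbon by a hindered alkyl ester. The forward reaction has to be an O-to-C acyl transfer that ends in the most acidic species present.

**Cut C2–C3 (18 to 11 + 17).** C2 is returned to the isobutyryl oxygen as an enol lactone. This splits the molecule into halves of 18 and 14 carbons, neither containing ring A. In 17 the β-diketone is masked, so it has no acidic proton that would quench an enolate, and C2 is activated. Cutting at the bridge instead (C3–C7 or C7–C8') would bring back two competing nucleophiles. The forward reaction asks a hard lactone enolate to choose the lactone carbonyl of 17; that choice also fixes which carbonyl on C1 ends up next to the bridge, and hence the configuration.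

**Cut C1–CH2(prenyl) (17 to 15 + 16).** Removing the prenyl group leaves the flat, achiral 4-hydroxy-2-pyrone 15 and prenyl acetate 16. Cutting C1–CH3 instead would call for an enantioselective methylation, which has much weaker precedent. The forward reaction is an asymmetric allylic alkylation of a stabilised prochiral nucleophile, with linear selectivity and C-attack.

**Cut the pyrone C–O bond and the C5–C(acyl) bond (15 to 14 to 12 + 13).** Opening the lactone gives the 3,5-dioxo ester 14. Its C5–C(acyl) bond comes from the dianion of ethyl 2-methylacetoacetate 12 and the Weinreb amide 13. Both are purchased and both forward steps are standard.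

**Cut C8'–C7, C7–C3 and O7'–C4 (11 to 6 + 7 + formaldehyde, via 8, 9 and 10).** The three-atom unit C7–C3–C4 comes from formaldehyde and Meldrum's acid 7. Formaldehyde meets two nucleophiles here, but they differ widely in acidity, so the Knoevenagel partner is settled. C8' is the only free ring B position and O7' is the only hydroxyl next to it, so the lactone can close in only one way. An acid-catalysed acrylic acid annulation would endanger ring C.

**Cut ring C, then the aryl ketone (6 to 5 to 3 + 4; 3 to 1 + 2).** The chromene is traced to the 4-O-(1,1-dimethylpropargyl) ether 5. The two positions ortho to its ether oxygen are equivalent, which fixes O1' para to the ketone. Ether 5 comes from phlorisobutyrophenone 3 and chloride 4, and 3 comes from phloroglucinol 1 and isobutyryl chloride 2.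

## Roads not taken

**Alternative 1:** (the obvious route) cuts both bonds of the bridge carbon C7.
- Forward key step: union of the chiral monomer A1 with chromene 6 and formaldehyde. A1 is made by catalytic asymmetric dearomative prenylation of 3-methylphlorisobutyrophenone A2.
- In A2 the unsubstituted ring carbon and three hydroxyls compete with the methyl-bearing carbon for the prenyl group.
- The bridging joins two nucleophiles of similar reactivity through one dielectrophile, so homodimers compete, and the bridge can scramble afterwards.
- The chosen plan makes the two bonds to C7 in separate events of different polarity and never has two like nucleophiles in one flask.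

**Alternative 2:** cuts C3–C7 only and treats the stereocentre as a desymmetrisation.
- Forward key step: the achiral trione A3 adds through one of its enantiotopic carbons to the o-quinone methide A4 under a chiral Brønsted acid or hydrogen-bond catalyst. This gives A5, which is then C-acylated at C5.
- The catalyst would have to tell methyl from prenyl two bonds away from the reacting carbon.
- The electrophile terminus is an unsubstituted CH2 and offers no steric handle, and A3 can react twice.
- The late acylation of A5 must spare two phenols and a labile bridge.
- The chosen plan sets C1 in a small rigid ring at the carbon where the bond is made.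

**Alternative 3:** cuts C5–C6 and C2–C3, the neighbouring [3+3] division of ring A.
- Forward key step: C-acylation of the β-diketone A6 (from opening 11 with the enolate of 3-methylbutan-2-one) by the malonyl half-ester chloride A7, followed by Dieckmann closure of C3 onto the ester.
- A6 has two free phenols that need protection.
- The closure requires a polyanion to attack a hindered alkyl ester, and the isobutyryl methine competes as a nucleophile for a ring of the same size.
- A7 needs a longer preparation than 17.
- The chosen plan keeps O7' masked and C4 activated by the same lactone, and it places the difficult bond first, between the two most reactive partners.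

Key step: step 8

Assumption: the sense of induction of the ligand on the anion of 15 cannot be derived safely from a model. Of the two equally available ligand enantiomers, the one that gives the configuration drawn is to be used, as checked by correlation of 17.

## Steps

Step 1
Reactants: 1 phloroglucinol (benzene-1,3,5-triol); 2 isobutyryl chloride
Product: 3 phlorisobutyrophenone, 2-methyl-1-(2,4,6-trihydroxyphenyl)propan-1-one
Conditions: AlCl3 (3.5 equiv), CH2Cl2–PhNO2, 0 to 40 °C; aq HCl
Reagents that add atoms: none
Why: Friedel–Crafts acylation of a very electron-rich arene; the first acyl group deactivates the ring and chelates aluminium, so monoacylation should prevail.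

Step 2
Reactants: 3 phlorisobutyrophenone; 4 3-chloro-3-methylbut-1-yne
Product: 5 1-[2,6-dihydroxy-4-(2-methylbut-3-yn-2-yloxy)phenyl]-2-methylpropan-1-one
Conditions: 4 (1.0 equiv), CuCl2·2H2O (1 mol %), DBU, MeCN, 0 °C
Reagents that add atoms: none
Why: Copper-catalysed O-propargylation of a phenol with a tertiary propargylic chloride; the hydroxyl para to the ketone is the most acidic and the least involved in chelation to the carbonyl, so it should be etherified first with one equivalent of 4.

Step 3
Reactants: 5 aryl 1,1-dimethylpropargyl ether
Product: 6 1-(5,7-dihydroxy-2,2-dimethyl-2H-chromen-6-yl)-2-methylpropan-1-one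
Conditions: xylenes, 140 °C
Reagents that add atoms: none
Why: Aromatic propargyl Claisen rearrangement followed by enolisation, 1,5-hydrogen shift and oxa-6π electrocyclisation; the two positions ortho to the ether oxygen are equivalent, so one chromene with O1' para to the ketone should result, and the chelated hydroxyls stay out of the closure.

Step 4
Reactants: 6 chromene; 7 Meldrum's acid (2,2-dimethyl-1,3-dioxane-4,6-dione)
Product: 11 tricyclic lactone, the δ-lactone of 3-(5,7-dihydroxy-6-isobutyryl-2,2-dimethyl-2H-chromen-8-yl)propanoic acid closed on O7' (a 3,4-dihydrocoumarin with 5'-OH free), via methylene Meldrum's acid 8 (not isolated), via Michael adduct 9 (not isolated), via carboxy lactone 10 (not isolated)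
Conditions: (CH2O)n, pyridine, 50 °C, then 100 °C
Reagents that add atoms: formaldehyde (from paraformaldehyde), C=O
Why: Three-component Knoevenagel–Michael condensation of the Yonemitsu type, known for phloroglucinols with aldehydes and Meldrum's acid, followed by attack of O7' on the dioxanedione (loss of acetone) and decarboxylation. C8' is the only free ring position and O7' the only adjacent hydroxyl, so regiochemistry is fixed, and the medium is never acidic enough to harm ring C.

Step 5
Reactants: 12 ethyl 2-methylacetoacetate; 13 N-methoxy-N-methylisobutyramide
Product: 14 ethyl 2,6-dimethyl-3,5-dioxoheptanoate (racemic, largely enolised)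
Conditions: LiN(i-Pr)2 (2.2 equiv), THF, −78 to 0 °C; 13, −78 to 0 °C; aq HCl
Reagents that add atoms: none
Why: γ-Acylation of a β-keto ester dianion at its more reactive terminal carbon; the Weinreb amide holds the tetrahedral adduct until work-up, so the acidic product does not consume the dianion.

Step 6
Reactants: 14 3,5-dioxo ester
Product: 15 4-hydroxy-6-isopropyl-3-methyl-2H-pyran-2-one
Conditions: DBU, toluene, 110 °C; aq HCl
Reagents that add atoms: none
Why: Base-mediated lactonisation of a 3,5-dioxo ester through the enol oxygen of the δ-carbonyl, driven by loss of ethanol and by formation of the acidic hydroxypyrone as its salt.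

Step 7
Reactants: 15 hydroxypyrone; 16 prenyl acetate (3-methylbut-2-en-1-yl acetate)
Product: 17 (3S)-6-isopropyl-3-methyl-3-(3-methylbut-2-en-1-yl)-2H-pyran-2,4(3H)-dione
Conditions: Pd2(dba)3·CHCl3 (2.5 mol %), DACH-phenyl Trost ligand (6 mol %, the enantiomer that delivers the 3S product), 1,1,3,3-tetramethylguanidine (1.1 equiv), toluene, 0 °C
Reagents that add atoms: none
Why: Tsuji–Trost asymmetric allylic alkylation of a prochiral cyclic β-dicarbonyl nucleophile; allylation of 4-hydroxy-2-pyrones at this carbon under zerovalent palladium is known, O-allylation is reversible, and a tertiary carbon nucleophile should take the unsubstituted terminus of the 1,1-dimethylallyl complex to give the linear prenyl group. The new stereocentre C1 is set by the chiral pocket of the ligand, which distinguishes the two faces of the planar pyrone anion through its unlike flanks (lactone carbonyl against enolate oxygen).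

Step 8
Reactants: 11 tricyclic lactone; 17 (S)-pyran-2,4-dione
Product: 19 target, (4R)-3,5-dihydroxy-6-{[5,7-dihydroxy-2,2-dimethyl-6-(2-methylpropanoyl)-2H-chromen-8-yl]methyl}-4-methyl-4-(3-methylbut-2-en-1-yl)-2-(2-methylpropanoyl)cyclohexa-2,5-dien-1-one, via acyl lactone 18 (not isolated)
Conditions: 11, LiN(SiMe3)2 (2.2 equiv), THF, −78 °C; 17 (1.0 equiv), −78 to 23 °C; cold dilute aq HCl
Reagents that add atoms: none
Why: Proposed new method: the lithium enolate of 11 (carbon C3) should add to the lactone carbonyl C2 of 17 and expel the β-diketone enolate to give 18, in which proton exchange places the charge on C5; C5 then attacks the aryl ester carbonyl C4, expels phenoxide O7' and closes ring A, so that two C–O bonds are traded for two C–C bonds with no atom lost. The closest known reaction types are the crossed Claisen acylation of lactone enolates by activated esters, the Baker–Venkataraman O-to-C acyl transfer and the Claisen-mode cyclisation of 3,5,7-triketo esters to acylphloroglucinols; what is new is that both acyl donors are lactones and that the two acylations run in one flask. Ring A is the only ring closed, by a 6-(enolexo)-exo-trig attack of the C5 enolate on C4, while both lactone rings open. No stereocentre is created: C1 arrives from 17 with none of its four bonds touched, the transient centre C3 of 18 vanishes on enolisation, and the descriptor changes from S to R only because C6 now outranks C2. The absolute configuration requires C3 to bond to the lactone carbonyl C2 and not to the ketone C6 of 17, which is secured because only the adduct at C2 can collapse with loss of a leaving group, whereas addition to C6 is a reversible aldol step. Conjugate attack at the oxygen-bearing alkene carbon of 17 is held back by its isopropyl group, by full substitution of that terminus and by the use of a hard lithium enolate at −78 °C. In the closure, O-acylated isomers are enol esters that revert, aldol-mode closure cannot end in an aromatic ring because C1 is quaternary, and 19 as its polyanion is by far the most stabilised species present, so the carbocycle is the thermodynamic sink. The free 5'-OH travels as its chelated lithium phenoxide, which is why a second equivalent of base is used and no protecting group is needed.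

## Compound list

1 | phloroglucinol | Oc1cc(O)cc(O)c1 | starting material
2 | isobutyryl chloride | CC(C)C(=O)Cl | starting material
3 | phlorisobutyrophenone | CC(C)C(=O)c1c(O)cc(O)cc1O | intermediate
4 | 3-chloro-3-methylbut-1-yne | CC(C)(Cl)C#C | starting material
5 | 1-[2,6-dihydroxy-4-(2-methylbut-3-yn-2-yloxy)phenyl]-2-methylpropan-1-one | CC(C)C(=O)c1c(O)cc(OC(C)(C)C#C)cc1O | intermediate
6 | 1-(5,7-dihydroxy-2,2-dimethyl-2H-chromen-6-yl)-2-methylpropan-1-one | CC(C)C(=O)c1c(O)cc2OC(C)(C)C=Cc2c1O | intermediate
7 | Meldrum's acid | CC1(C)OC(=O)CC(=O)O1 | starting material
8 | methylene Meldrum's acid (5-methylidene-2,2-dimethyl-1,3-dioxane-4,6-dione) | C=C1C(=O)OC(C)(C)OC1=O | intermediate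
9 | 5-[(5,7-dihydroxy-6-isobutyryl-2,2-dimethyl-2H-chromen-8-yl)methyl]-2,2-dimethyl-1,3-dioxane-4,6-dione | CC(C)C(=O)c1c(O)c(CC2C(=O)OC(C)(C)OC2=O)c2OC(C)(C)C=Cc2c1O | intermediate
10 | α-carboxylic acid of lactone 11 (racemic) | CC(C)C(=O)c1c(O)c2C=CC(C)(C)Oc2c2CC(C(=O)O)C(=O)Oc12 | intermediate
11 | tricyclic lactone (dihydrocoumarin closed on O7', 5'-OH free) | CC(C)C(=O)c1c(O)c2C=CC(C)(C)Oc2c2CCC(=O)Oc12 | intermediate
12 | ethyl 2-methylacetoacetate | CCOC(=O)C(C)C(C)=O | starting material
13 | N-methoxy-N-methylisobutyramide | CON(C)C(=O)C(C)C | starting material
14 | ethyl 2,6-dimethyl-3,5-dioxoheptanoate | CCOC(=O)C(C)C(=O)CC(=O)C(C)C | intermediate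
15 | 4-hydroxy-6-isopropyl-3-methyl-2H-pyran-2-one | CC(C)C1=CC(O)=C(C)C(=O)O1 | intermediate
16 | prenyl acetate | CC(C)=CCOC(C)=O | starting material
17 | (3S)-6-isopropyl-3-methyl-3-(3-methylbut-2-en-1-yl)-2H-pyran-2,4(3H)-dione | CC(C)=CC[C@]1(C)C(=O)OC(C(C)C)=CC1=O | intermediate
18 | lactone 11 acylated at its α-carbon C3 by the (2S)-2,6-dimethyl-2-(3-methylbut-2-en-1-yl)-3,5-dioxoheptanoyl group (C3 epimers and enol forms) | CC(C)=CC[C@@](C)(C(=O)CC(=O)C(C)C)C(=O)C1Cc2c(OC1=O)c(C(=O)C(C)C)c(O)c1C=CC(C)(C)Oc21 | intermediate
19 | CNP0319758.1, (R) at C1 | CC(C)=CC[C@]1(C)C(O)=C(Cc2c(O)c(C(=O)C(C)C)c(O)c3c2OC(C)(C)C=C3)C(=O)C(C(=O)C(C)C)=C1O | target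

## Step count and risks

Total: 8 steps. Longest linear sequence: 5 steps (1, 2, 3, 4, 8); the second branch (5, 6, 7) joins at step 8.

**Step 8 (key step, proposed new method).**
- What may go wrong:
  - loss of site selectivity on 17, through conjugate addition–elimination at the oxygen-bearing alkene carbon or proton transfer from the isopropyl methine to the enolate;
  - self-condensation of the aryl lactone enolate before 17 is added;
  - stalling at the open stage if the charge rests on the C2–C3–C4 β-keto lactone unit and deactivates C4.
- Fallback (sets out from 17 and 6, returns at 19, and gives up the lactone union for a stepwise ring synthesis and a known bridging):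
  - Methanolysis of 17 with NaOMe in MeOH should give methyl (2S)-2,6-dimethyl-2-(3-methylbut-2-en-1-yl)-3,5-dioxoheptanoate F1.
  - C-acetylation of its magnesium enolate (MgCl2, pyridine, acetyl chloride) should give methyl (2S)-4-acetyl-2,6-dimethyl-2-(3-methylbut-2-en-1-yl)-3,5-dioxoheptanoate F2.
  - Claisen-mode Dieckmann closure with KOt-Bu in THF should give the monomer (4R)-3,5-dihydroxy-2-isobutyryl-4-methyl-4-(3-methylbut-2-en-1-yl)cyclohexa-2,5-dien-1-one F3.
  - In parallel, 6 is aminomethylated at C8' with dimethylmethyleneammonium iodide to the Mannich base 1-{8-[(dimethylamino)methyl]-5,7-dihydroxy-2,2-dimethyl-2H-chromen-6-yl}-2-methylpropan-1-one F4.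
  - Heating F4 with F3 in toluene releases the o-quinone methide, which F3 traps at C3 to give 19.

**Step 7.**
- What may go wrong:
  - poor facial selectivity on a small flat nucleophile;
  - erosion of enantiopurity by reversible ionisation of the C1–prenyl bond, since the pyrone anion is a good leaving group;
  - O-alkylation that does not revert at low temperature;
  - attack at the substituted allyl terminus.
- Fallback (sets out from 15, returns at 17, and replaces catalyst control by chirality transfer from a stereocentre that is later excised):
  - Mitsunobu etherification of 15 with (R)-but-3-en-2-ol (PPh3, DIAD, THF), with inversion, should give 4-{[(2S)-but-3-en-2-yl]oxy}-6-isopropyl-3-methyl-2H-pyran-2-one F5.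
  - Claisen rearrangement in toluene at 110 °C, through the chair with the methyl group equatorial, should give (3S)-3-[(2E)-but-2-en-1-yl]-6-isopropyl-3-methyl-2H-pyran-2,4(3H)-dione F6.
  - Cross metathesis with 2-methylbut-2-ene (second-generation Grubbs catalyst, CH2Cl2, 40 °C) converts the crotyl group into prenyl and gives 17.
  - This sequence also provides an independent correlation of the configuration of 17.

**Step 4.**
- What may go wrong:
  - double arylation of formaldehyde, which would bridge two chromene units;
  - sluggish attack by C8' because the ketone lowers the nucleophilicity of ring B;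
  - thermal breakdown of Meldrum's acid before the Michael step.
- Fallback (sets out from 6, returns at 11, and builds the three carbons by olefination):
  - Vilsmeier–Haack formylation (POCl3, DMF) should give 5,7-dihydroxy-6-isobutyryl-2,2-dimethyl-2H-chromene-8-carbaldehyde F7.
  - Wittig reaction with ethyl (triphenylphosphoranylidene)acetate should give ethyl (E)-3-(5,7-dihydroxy-6-isobutyryl-2,2-dimethyl-2H-chromen-8-yl)acrylate F8.
  - Heating F8 in N,N-diethylaniline should isomerise and lactonise it to the pyranocoumarin F9.
  - Conjugate reduction with [(Ph3P)CuH]6 in toluene should touch only the α,β-unsaturated lactone and give 11.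

**Step 2.**
- What may go wrong: alkylation on a ring carbon or on more than one hydroxyl, since all three hydroxyls and two ring carbons are nucleophilic.
- Fallback (sets out from 3, returns at 6, and skips 5): condensation of 3 with 3-methylbut-2-enal under ethylenediammonium diacetate catalysis in toluene at 80 °C (Knoevenagel condensation, then oxa-6π electrocyclisation). This accepts a chromatographic separation of the two chromene orientations in exchange for one step fewer.

## Further compounds

F1 | step 8 | methyl (2S)-2,6-dimethyl-2-(3-methylbut-2-en-1-yl)-3,5-dioxoheptanoate | CC(C)=CC[C@](C)(C(=O)OC)C(=O)CC(=O)C(C)C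
F2 | step 8 | methyl (2S)-4-acetyl-2,6-dimethyl-2-(3-methylbut-2-en-1-yl)-3,5-dioxoheptanoate | CC(C)=CC[C@](C)(C(=O)OC)C(=O)C(C(C)=O)C(=O)C(C)C
F3 | step 8 | (4R)-3,5-dihydroxy-2-isobutyryl-4-methyl-4-(3-methylbut-2-en-1-yl)cyclohexa-2,5-dien-1-one | CC(C)=CC[C@]1(C)C(O)=CC(=O)C(C(=O)C(C)C)=C1O
F4 | step 8 | 1-{8-[(dimethylamino)methyl]-5,7-dihydroxy-2,2-dimethyl-2H-chromen-6-yl}-2-methylpropan-1-one | CC(C)C(=O)c1c(O)c(CN(C)C)c2OC(C)(C)C=Cc2c1O
F5 | step 7 | 4-{[(2S)-but-3-en-2-yl]oxy}-6-isopropyl-3-methyl-2H-pyran-2-one | CC(C)C1=CC(O[C@@H](C)C=C)=C(C)C(=O)O1
F6 | step 7 | (3S)-3-[(2E)-but-2-en-1-yl]-6-isopropyl-3-methyl-2H-pyran-2,4(3H)-dione | C/C=C/C[C@]1(C)C(=O)OC(C(C)C)=CC1=O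
F7 | step 4 | 5,7-dihydroxy-6-isobutyryl-2,2-dimethyl-2H-chromene-8-carbaldehyde | CC(C)C(=O)c1c(O)c(C=O)c2OC(C)(C)C=Cc2c1O
F8 | step 4 | ethyl (E)-3-(5,7-dihydroxy-6-isobutyryl-2,2-dimethyl-2H-chromen-8-yl)acrylate | CCOC(=O)/C=C/c1c(O)c(C(=O)C(C)C)c(O)c2C=CC(C)(C)Oc12
F9 | step 4 | pyranocoumarin (3,4-didehydro analogue of lactone 11) | CC(C)C(=O)c1c(O)c2C=CC(C)(C)Oc2c2C=CC(=O)Oc12
F0 | step 2 | none | none
A1 | alternative 1 | (4R)-3,5-dihydroxy-2-isobutyryl-4-methyl-4-(3-methylbut-2-en-1-yl)cyclohexa-2,5-dien-1-one | CC(C)=CC[C@]1(C)C(O)=CC(=O)C(C(=O)C(C)C)=C1O
A2 | alternative 1 | 3-methylphlorisobutyrophenone, 2-methyl-1-(2,4,6-trihydroxy-3-methylphenyl)propan-1-one | CC(C)C(=O)c1c(O)cc(O)c(C)c1O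
A3 | alternative 2 | 2-methyl-2-(3-methylbut-2-en-1-yl)cyclohexane-1,3,5-trione (achiral) | CC(C)=CCC1(C)C(=O)CC(=O)CC1=O
A4 | alternative 2 | o-quinone methide of the chromene half (8'-methylidene, 7'-oxo) | C=C1C(=O)C(C(=O)C(C)C)=C(O)C2=C1OC(C)(C)C=C2
A5 | alternative 2 | target lacking the isobutyryl group on C5 | CC(C)=CC[C@]1(C)C(O)=C(Cc2c(O)c(C(=O)C(C)C)c(O)c3c2OC(C)(C)C=C3)C(=O)C=C1O
A6 | alternative 3 | 1-(5,7-dihydroxy-6-isobutyryl-2,2-dimethyl-2H-chromen-8-yl)-6-methylheptane-3,5-dione | CC(C)C(=O)CC(=O)CCc1c(O)c(C(=O)C(C)C)c(O)c2C=CC(C)(C)Oc12
A7 | alternative 3 | methyl (2R)-2-(chlorocarbonyl)-2,5-dimethylhex-4-enoate | CC(C)=CC[C@](C)(C(=O)OC)C(=O)Cl
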